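Early on, G comes fast and L slowly: at 4.00 h the birch run holds 83.9 % of G and 0.2 % of L. So you can build delta from D ⇌ G, catalysed by X, and add the slower steps afterwards.

| setting | birch | ash | cedar | epsilon | gamma | delta | zeta |
|---|---|---|---|---|---|---|---|
| D | 0.050 M | 0.20 M | 0.10 M | 0.10 M | 0.10 M | 0.10 M | 0.10 M |
| Q | 1.2 equiv | 1.2 equiv | 1.2 equiv | 1.20 equiv | 1.20 equiv | 1.20 equiv | 1.20 equiv |
| X | 5.8 mol% | 5.8 mol% | 5.8 mol% | 5.8 mol% | 5.8 mol% | 5.8 mol% | 5.8 mol% |
| E | 10 mol% | 10 mol% | 15 mol% | 10 mol% | 10 mol% | 10 mol% | 10 mol% |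
| temperature | 40 °C | 70 °C | 40 °C | 95 °C | 70 °C | 45 °C |  |
| remark | run made earlier | run made earlier | run made earlier |  |  |  | at 45 °C until 40 min, from then on at 95 °C |
| time |  |  |  | 3.0 h | 3.0 h | 3.0 h | 3.0 h |

- birch (time / h: G / %, L / %): 4.00: 83.9, 0.2; 8.00: 93.7, 1.4; 12.0: 95.0, 3.0; 20.0: 94.0, 3.4; 30.0: 90.9, 5.7; 60.0: 88.2, 7.1
- ash (time / h: G / %, L / %): 0.833: 63.0, 13.5; 2.50: 53.2, 26.0; 5.00: 45.3, 38.7; 6.00: 41.2, 41.2; 10.0: 33.2, 52.6; 15.0: 27.6, 62.1
- cedar (time / h: G / %, L / %): 4.00: 92.3, 3.2; 8.00: 87.4, 7.7; 15.0: 84.8, 12.7; 30.0: 78.1, 19.7; 60.0: 69.3, 30.9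

(each reading ± 1 percentage point)

1. the best flask by amount of G, in percent of the D charged; "all alike" if 1.5 percentage points covers them all (epsilon / gamma / delta / zeta / all alike)
2. amount of G at the end, in percent of the D charged, epsilon
3. amount of G at the end, in percent of the D charged, gamma
4. amount of G at the end, in percent of the D charged, delta
5. amount of G at the end, in percent of the D charged, zeta

- what is said of L includes J
- steps thought possible: D + X <-> X + G; Q + E + G -> E + L; E <-> Z; E + L <-> J

1. Main step. Let K be G/D late in a run, with D the charge minus G and L. The last 4 ash readings give K = 2.54 at 70 °C, and the last 3 birch readings give 25.5 at 40 °C. Both carry the scatter. Taking ln K as linear in 1/T gives 16.9 at delta's 45 °C. Now define the ceiling share s = K/(1+K), the part of D plus G that stands as G at equilibrium (thermodynamic control). For delta, s = 94.4 %, higher than the 71.7 % at 70 °C.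

2. Its clock. The birch reading at 4.00 h, set against that run's ceiling of 96.2 %, gives a time constant. Delta has twice the concentration of X, so at 40 °C a flask of delta's concentration has a time constant τ of 0.967 h. Delta's 3.0 h is longer than that, and 4.49 % of the approach stays open at this rate. I take this as the low side of G, since delta runs warmer than birch.

3. Add the drain. Q and E turn G into L. Cedar made 3.2 % of L in 4.00 h with 15 mol% of E. Scaled to delta's 10 mol% of E and 3.0 h, that is 1.60 % of L, before any allowance for the warmer bath.

4. Add the E forms. Z and J are further forms of E, and the steps thought possible let them take E out of the drain. Cedar's L grows more slowly late on: 11 percentage points over the final 30.0 h, against 3.2 % over the first 4.00 h. I leave my L at the early rate.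

5. My reckoning. I expect G in delta between the ceiling s and that figure less the lag, 90.2 %. At the ceiling G is s times the part of the charge not turned to L, so the small L of step 3 comes off this bracket. The low side still stands above the ceiling at gamma's temperature, so I put delta above gamma.

6. The forecast names delta as best. It gives 91 % for delta (87 % to 95 %), 65 % for gamma, 26 % for epsilon and 27 % for zeta, and says: “Zeta re-equilibrates at 95 °C, so it ends like epsilon with slightly less L.”

7. The flasks give 25.7 % for epsilon, 63.4 % for gamma, 90.6 % for delta and 27.0 % for zeta, so delta is best.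

    D + X ⇌ X + G (K = 2.50, k = 0.250 L mol⁻¹ s⁻¹, Ea = 47.0 kJ mol⁻¹, ΔH = −66.0 kJ mol⁻¹)
    Q + E + G → E + L (k = 0.0180 L² mol⁻² s⁻¹, Ea = 68.0 kJ mol⁻¹)
    E ⇌ Z (K = 0.330, k = 7.00 × 10⁻⁵ s⁻¹, Ea = 106 kJ mol⁻¹, ΔH = −29.0 kJ mol⁻¹)
    E + L ⇌ J (K = 16.0 L mol⁻¹, k = 0.0310 L mol⁻¹ s⁻¹, Ea = 64.0 kJ mol⁻¹, ΔH = −32.0 kJ mol⁻¹)
    (constants at 70 °C)

8. Delta's 90.6 % falls inside my bracket, and its L is 2.48 %. Now take the neighbour with 2.5 mol% of E, the same flask in every other charge. The ceiling is unchanged, so s times the L difference, 2.48 % against 0.638 %, promises 1.7 points more G. That neighbour gives 92.3 % of G, 1.7 points above delta, with 7.04 % of D still there.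

The readings come from a simulation with constants of no real substance, noise included.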